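The earlier runs and the new flask stem from a simulated flask from invented constants; noise was put on by code.

The solid electrophile dissolves slowly, and we want to know how much of it has reacted by 2.0 min in two flasks, larch and cedar, which differ in their equivalents of nucleophile.

| flask | solid electrophile | nucleophile | protic impurity | remark | time |
|---|---|---|---|---|---|
| Wednesday's | 1 M | 1.3 equiv | 0.30 M | run made earlier |  |
| Friday's | 1 M | 2.3 equiv | 0.30 M | run made earlier |  |
| larch | 1.0 M | 2.00 equiv | 0.300 M |  | 2.0 min |
| cedar | 1.0 M | 1.00 equiv | 0.300 M |  | 2.0 min |

| run | time / s | solid electrophile / % | product / % |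
|---|---|---|---|
| Wednesday's | 10.0 | 93.8 | 1.9 |
| Wednesday's | 15.0 | 89.8 | 1.8 |
| Wednesday's | 25.0 | 82.1 | 3.3 |
| Wednesday's | 30.0 | 79.7 | 3.0 |
| Wednesday's | 40.0 | 72.6 | 5.1 |
| Wednesday's | 50.0 | 68.4 | 7.3 |
| Wednesday's | 60.0 | 59.3 | 8.1 |
| Friday's | 10.0 | 93.1 | 2.4 |
| Friday's | 15.0 | 89.5 | 3.3 |
| Friday's | 25.0 | 81.7 | 2.9 |
| Friday's | 40.0 | 72.5 | 4.8 |
| Friday's | 50.0 | 66.1 | 8.6 |
| Friday's | 60.0 | 59.7 | 14.4 |

(scatter of a reading: 1 percentage point)

- at the start none of the solid electrophile is in solution
- what has only dissolved of solid electrophile counts as not reacted

* part of the solid electrophile that has reacted (what has only dissolved counts as not reacted) at the end, larch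
* part of the solid electrophile that has reacted (what has only dissolved counts as not reacted) at the end, cedar
* what raising the equivalents of nucleophile from its lowest to its highest value here does to the part of the solid electrophile that has reacted (what has only dissolved counts as not reacted) (changes below 5 percentage points count as none) (it falls / no change / it rises)

By the last reading, the solid has lost 40.7% on Wednesday and 40.3% on Friday. Nucleophile leaves this loss unchanged within the scatter, so we take it as steady, which gives 81.0% by 2.0 min.

We divide product by solid lost at the last reading, and then by the equivalents of nucleophile. Time does not drop out of this ratio: before that division, Friday reads 0.158 at 25.0 s and 0.357 at 60.0 s, so what we carry is a share at the last reading. Wednesday gives 0.153 and Friday 0.155, so we carry their mean, 0.154, the product share per equivalent.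

Holding that share to 2.0 min is a rough assumption of ours, and it puts product at 25.0% in larch and 12.5% in cedar. At the last readings, what has left the solid without becoming product is 32.6% and 25.9%, near the impurity's charge of 30.0% of the solid's. We assume the impurity consumes that much dissolved electrophile, which gives 55.0% reacted for larch and 42.5% for cedar.

The forecast says 33% (25% to 42%) for larch and 16% (11% to 23%) for cedar, and for the trend, it rises. Its grounds differ from ours: “I assume the impurity quickly destroys 0.30 M nucleophile”.

The flasks give 54.9% for larch and 46.5% for cedar, and for the trend, it rises, by 8.3 percentage points.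

    electrophile + protic impurity → quenched substrate (k = 0.200 M⁻¹ s⁻¹)
    nucleophile + acid set free ⇌ protonated nucleophile, settled at all times (K = 3300 M⁻¹)
    solid electrophile ⇌ electrophile, rate k3*(cs3 - [electrophile]) while solid is left; crystals form when [electrophile] > cs3 (solubility = 0.830 M, k = 0.00900 s⁻¹)
    2 nucleophile → homo dimer (k = 0.00130 M⁻¹ s⁻¹)
    electrophile + nucleophile → acid set free + product (k = 0.0150 M⁻¹ s⁻¹)

Larch shows a product share per equivalent of 0.173 against the carried 0.154. The same flask with 0.500 equiv of nucleophile, reckoned from 0.154 and the impurity's charge at 36.2%, gives 39.7%. Just after the start of larch, electrophile goes to quenched substrate at 2.0 times the rate at which it goes to product, and by 2.00 min that ratio is 0.27. At that time larch holds 28.3% quenched substrate beside 26.6% product.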